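**Plan**
- The retrosynthesis first cuts the C2–Br bond and then the C3–S bond of the pyrrole ring. This leads back to 4,5,6-tribromo-1H-indole, dimethyl disulfide and N-bromosuccinimide.
- Enabling feature: the enamine-like pyrrole carbons C3 and C2 of that indole are its most nucleophilic atoms, C3 ahead of C2. The benzene ring, brominated at C4, C5 and C6, is deactivated, so sulfur lands on C3 and the fourth bromine on C2.
- The pyrrole ring is cut at N1–C2 and C2–C3 (Leimgruber–Batcho) to 1,2,3-tribromo-4-methyl-5-nitrobenzene. Its C–Br bonds go back to 3-methyl-4-nitroaniline: Sandmeyer for the central bromine, amine-directed bromination for the outer two.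
- Forward order: the purchased benzene ring is tribrominated, the pyrrole ring is closed onto it, and C3 and C2 are substituted last in one flask.
- Stereochemistry: the target is achiral and has no stereocentre. The only stereo-element on the way, the E enamine double bond, vanishes on ring closure.

Key step: step 5

Remark on the chemistry: methanesulfenyl chloride is assumed to be made as a CH2Cl2 solution just before use and transferred without isolation, so its formation is counted within step 5.

**Step 1**
Reactants: 1 3-methyl-4-nitroaniline
Product: 2 2,6-dibromo-3-methyl-4-nitroaniline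
Conditions: Br2 (2.1 equiv), AcOH, rt to 50 °C
Reagents that add atoms: bromine, BrBr
Why: In this electrophilic aromatic bromination the amino group outweighs the nitro group and directs to its two free ortho carbons (C2 and C6), the para carbon being occupied by nitro, so the reaction should stop cleanly at the dibromide.

**Step 2**
Reactants: 2 2,6-dibromo-3-methyl-4-nitroaniline
Product: 4 1,2,3-tribromo-4-methyl-5-nitrobenzene, via diazonium bromide 3 (not isolated)
Conditions: t-BuONO (1.5 equiv), CuBr2 (1.2 equiv), MeCN, 60 °C
Reagents that add atoms: CuBr2, [Cu+2].[Br-].[Br-]; tert-butyl nitrite, CC(C)(C)ON=O (supplies only the outer nitrogen of 3)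
Why: A Sandmeyer bromination under aprotic alkyl nitrite/CuBr2 conditions suits a weakly basic, doubly ortho-substituted aniline that diazotises poorly in dilute aqueous acid, the aryl radical released from 3 being capped by bromine transfer from copper, and the methyl group lies meta to the diazonium carbon so that no indazole can form.

**Step 3**
Reactants: 4 1,2,3-tribromo-4-methyl-5-nitrobenzene
Product: 5 (E)-N,N-dimethyl-2-(2,3,4-tribromo-6-nitrophenyl)ethen-1-amine
Conditions: Me2NCH(OMe)2 (3 equiv), DMF, 110 °C, N2 stream to carry off MeOH
Reagents that add atoms: N,N-dimethylformamide dimethyl acetal, COC(OC)N(C)C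
Why: In this first stage of the Leimgruber–Batcho indole synthesis the methyl C–H bonds, acidified by the ortho nitro group and the three bromines, condense with the formamide acetal to the thermodynamically favoured push–pull E enamine, and omitting the usual pyrrolidine additive keeps a strong amine nucleophile away from the bromine para to nitro.

**Step 4**
Reactants: 5 (E)-N,N-dimethyl-2-(2,3,4-tribromo-6-nitrophenyl)ethen-1-amine
Product: 7 4,5,6-tribromo-1H-indole, via amino enamine 6 (not isolated)
Conditions: Fe powder (8 equiv), AcOH/EtOH, 80 °C
Reagents that add atoms: none
Why: In this second stage of the Leimgruber–Batcho synthesis a Béchamp-type reduction of the nitro group gives aniline 6, whose nitrogen closes the pyrrole ring by 5-exo-trig attack on the C-protonated enamine (an iminium carbon) and aromatises by expelling dimethylamine, while iron in acetic acid, unlike catalytic hydrogenation, leaves aryl C–Br bonds alone.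

**Step 5**
Reactants: 7 4,5,6-tribromo-1H-indole; 8 dimethyl disulfide; 9 N-bromosuccinimide
Product: 12 2,4,5,6-tetrabromo-3-methylsulfanyl-1H-indole, via methanesulfenyl chloride 10 (not isolated), via 4,5,6-tribromo-3-methylsulfanyl-1H-indole 11 (not isolated)
Conditions: 8 (0.52 equiv), SO2Cl2 (0.50 equiv), CH2Cl2, −20 to 0 °C; cannulate into 7, CH2Cl2, 0 °C to rt; Ar purge; 9 (1.0 equiv), 0 °C, dark, anhydrous
Reagents that add atoms: dimethyl disulfide 8, CSSC; N-bromosuccinimide 9, O=C1CCC(=O)N1Br; sulfuryl chloride, O=S(=O)(Cl)Cl (supplies only the chlorine of 10)
Why: Chlorinolysis of the S–S bond of 8 by SO2Cl2 gives sulfenyl chloride 10, which attacks C3 of 7, the carbon of highest enamine-type electron density, to give an N1-stabilised 3H-indolium cation that loses its C3 proton and furnishes 11. NBS then transfers electrophilic bromine to the pyrrole ring of 11, most plausibly by ipso attack at C3 (or initial attack at sulfur) followed by migration of bromine to the neighbouring C2 and loss of the C2 proton, which restores the aromatic indole as 12. Both halves are known electrophilic substitutions of indoles, namely C3 sulfenylation by sulfenyl chlorides and C2 halogenation of 3-sulfanylindoles by N-halosuccinimides, run here one after the other in a single flask. No ring is closed and no stereocentre is created. The site selectivity needed is pyrrole ring over benzene ring and C3 before C2: the bromines at C4, C5 and C6 deactivate the carbocycle and leave only C7–H, which is far less nucleophilic than the C2=C3 bond, the innate C3-over-C2 preference places sulfur on C3, and the sulfanyl group then leaves C2 as the only carbon at which substitution can end. Chemoselectivity at sulfur is secured by one equivalent of each electrophile, a slight deficit of SO2Cl2 relative to 8 so that no chlorinating agent survives, exclusion of water so that a bromosulfonium ion cannot collapse to the sulfoxide, and removal of HCl and SO2 by the argon purge before 9 is added.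

**Compound list**
1 | 3-methyl-4-nitroaniline | Cc1cc(N)ccc1[N+](=O)[O-] | starting material
2 | 2,6-dibromo-3-methyl-4-nitroaniline | Cc1c(Br)c(N)c(Br)cc1[N+](=O)[O-] | intermediate
3 | 2,6-dibromo-3-methyl-4-nitrobenzenediazonium bromide (not isolated) | Cc1c(Br)c([N+]#N)c(Br)cc1[N+](=O)[O-].[Br-] | intermediate
4 | 1,2,3-tribromo-4-methyl-5-nitrobenzene (2,3,4-tribromo-6-nitrotoluene) | Cc1c(Br)c(Br)c(Br)cc1[N+](=O)[O-] | intermediate
5 | (E)-N,N-dimethyl-2-(2,3,4-tribromo-6-nitrophenyl)ethen-1-amine | CN(C)/C=C/c1c(Br)c(Br)c(Br)cc1[N+](=O)[O-] | intermediate
6 | 3,4,5-tribromo-2-[(E)-2-(dimethylamino)ethenyl]aniline (not isolated) | CN(C)/C=C/c1c(Br)c(Br)c(Br)cc1N | intermediate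
7 | 4,5,6-tribromo-1H-indole | Brc1cc2[nH]ccc2c(Br)c1Br | intermediate
8 | dimethyl disulfide | CSSC | starting material
9 | N-bromosuccinimide | O=C1CCC(=O)N1Br | starting material
10 | methanesulfenyl chloride (not isolated) | CSCl | intermediate
11 | 4,5,6-tribromo-3-methylsulfanyl-1H-indole (not isolated) | CSc1c[nH]c2cc(Br)c(Br)c(Br)c12 | intermediate
12 | 2,4,5,6-tetrabromo-3-methylsulfanyl-1H-indole | CSc1c(Br)[nH]c2cc(Br)c(Br)c(Br)c12 | target

Total step count: 5
Longest linear sequence: 5 steps (1 → 2 → 4 → 5 → 7 → 12)

**Steps most likely to fail**

**Step 5.**
- Attack of the sulfenyl chloride may be slow, because the indole is drained by three bromines and crowded by the peri bromine at C4.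
- A second sulfenylation or acid-induced scrambling of the sulfanyl group may occur.
- NBS may be consumed by residual HCl, SO2 or the thioether sulfur.

The fallback sets out from 7 and separates the two events through a sulfonium salt. Treatment of 7 with the chlorosulfonium reagent formed from Me2S and N-chlorosuccinimide (CH2Cl2, −20 °C) should give (4,5,6-tribromo-1H-indol-3-yl)dimethylsulfonium chloride F1. This salt can be filtered free of all by-products, and its positive charge prevents a second substitution. Heating it in refluxing xylene lets chloride remove one S-methyl group by SN2 attack. That delivers 11 as an isolated, purified compound, and the route is rejoined there. Bromination of 11 with 9 is then carried out in a separate, acid-free flask.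

**Step 3.**
- Methoxide or dimethylamine liberated from the acetal may displace the bromine para to the nitro group.
- Condensation may be slow at a methyl group wedged between bromine and nitro.

The fallback sets out from 4 and brings in C2 of the indole from nitromethane under non-basic conditions. Wohl–Ziegler bromination (9, AIBN, PhCF3, reflux) should give 1,2,3-tribromo-4-(bromomethyl)-5-nitrobenzene F2. Oxidation with N-methylmorpholine N-oxide in MeCN should give 2,3,4-tribromo-6-nitrobenzaldehyde F3. Henry condensation with MeNO2 and NH4OAc in AcOH should give 1,2,3-tribromo-5-nitro-4-[(E)-2-nitroethenyl]benzene F4. Reductive cyclisation of this 2,β-dinitrostyrene with Fe powder and silica gel in AcOH/toluene rejoins the route at 7.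

**Step 4.**
- C–Br bonds may undergo reductive cleavage.
- The reduction may stall at the hydroxylamine stage.
- The electron-rich amino enamine may polymerise in hot acid before the ring closes.

The fallback sets out from 5 and decouples reduction from cyclisation. Methanolysis of the enamine (MeOH, TsOH, reflux) should give 1,2,3-tribromo-4-(2,2-dimethoxyethyl)-5-nitrobenzene F5. Mild nitro reduction with Na2S2O4 in aqueous THF should give 3,4,5-tribromo-2-(2,2-dimethoxyethyl)aniline F6. Brief exposure to dilute HCl in THF at rt unmasks the aldehyde and closes the pyrrole ring, rejoining the route at 7.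

**Further compounds**
F1 | step 5 | (4,5,6-tribromo-1H-indol-3-yl)dimethylsulfonium chloride | C[S+](C)c1c[nH]c2cc(Br)c(Br)c(Br)c12.[Cl-]
F2 | step 3 | 1,2,3-tribromo-4-(bromomethyl)-5-nitrobenzene | BrCc1c(Br)c(Br)c(Br)cc1[N+](=O)[O-]
F3 | step 3 | 2,3,4-tribromo-6-nitrobenzaldehyde | O=Cc1c(Br)c(Br)c(Br)cc1[N+](=O)[O-]
F4 | step 3 | 1,2,3-tribromo-5-nitro-4-[(E)-2-nitroethenyl]benzene | O=[N+]([O-])/C=C/c1c(Br)c(Br)c(Br)cc1[N+](=O)[O-]
F5 | step 4 | 1,2,3-tribromo-4-(2,2-dimethoxyethyl)-5-nitrobenzene | COC(Cc1c(Br)c(Br)c(Br)cc1[N+](=O)[O-])OC
F6 | step 4 | 3,4,5-tribromo-2-(2,2-dimethoxyethyl)aniline | COC(Cc1c(Br)c(Br)c(Br)cc1N)OC
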